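**Strategy.** With the chain numbered from the ester carbonyl (C1), everything rests on disconnecting the O–C8 bond of the oxolane ring (O, C5–C8). C8 is both the carbon on the ring oxygen and the neighbour of the C9≡C10 triple bond. A leaving group there, beside a terminal alkyne, departs under monovalent copper catalysis and leaves a flat allenylidene that the C5 hydroxyl traps. One operation thus closes the ring, sets 8S from an epimeric mixture under ligand control and keeps the C10–H alkyne for coupling. The precursor is the open C1–C10 chain: C1 silyl ether, free 5R hydroxyl, terminal alkyne and a C8 pentafluorobenzoate, since acetate ionises poorly at alkyl-substituted carbons.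

Key step: step 7

Abbreviations: TBDPS = tert-butyldiphenylsilyl; TES = triethylsilyl; Ph-pybox = 2,6-bis(4-phenyl-4,5-dihydro-1,3-oxazol-2-yl)pyridine.

Structure check: the target is 5R,8S, which is the 2,5-trans oxolane. C5 keeps the spatial arrangement of (S)-1,2-epoxyhex-5-ene, and the descriptor becomes R only because the CIP ranking of the two carbon arms swaps. Carbon sources are C1–C3 from bromopropanol, C4–C8 from the epoxide, C9–C10 from the ethynyl reagent, C11–C17 from heptynol, C18–C19 and C20 from two ylides. C1 stays a silyl ether until after ring closure because a C1 ester would lactonise onto the free C5 hydroxyl.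

Assumption: which Ph-pybox enantiomer is matched with the 5R centre cannot be derived from the known aromatic cases, so step 7 is written with (S,S)-Ph-pybox, and the equally available (R,R) form takes its place if a test run points that way.

**Step 1**
Reactants: 1 3-bromopropan-1-ol
Product: 2 (3-bromopropoxy)(tert-butyl)diphenylsilane
Conditions: TBDPSCl, imidazole, CH2Cl2, 0 °C to rt
Reagents that add atoms: tert-butyl(chloro)diphenylsilane (TBDPSCl), CC(C)(C)[Si](Cl)(c1ccccc1)c1ccccc1
Why: Imidazole-promoted O-silylation of a primary alcohol is routine, and the very acid-stable TBDPS ether is chosen so that it outlasts the later acidic removal of the TES group.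

**Step 2**
Reactants: 2 (3-bromopropoxy)(tert-butyl)diphenylsilane; 3 (S)-1,2-epoxyhex-5-ene
Product: 5 (5R)-9-[(tert-butyldiphenylsilyl)oxy]non-1-en-5-ol, via Grignard reagent 4 (not isolated)
Conditions: Mg, THF, 40 °C; then CuI (10 mol %), 3, THF, −30 to 0 °C
Reagents that add atoms: none
Why: Copper-catalysed Grignard opening of a monosubstituted epoxide is an SN2 attack at the unhindered CH2 terminus, so the C–O bond at the stereocentre is never touched and the configuration of 3 is carried over intact as 5R.

**Step 3**
Reactants: 5 (5R)-9-[(tert-butyldiphenylsilyl)oxy]non-1-en-5-ol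
Product: 6 (5R)-9-[(tert-butyldiphenylsilyl)oxy]-5-[(triethylsilyl)oxy]non-1-ene
Conditions: TESCl, imidazole, CH2Cl2, 0 °C to rt
Reagents that add atoms: chlorotriethylsilane (TESCl), CC[Si](Cl)(CC)CC
Why: Routine silyl ether formation, which stops the γ-hydroxy aldehyde of the next step from closing to a lactol and keeps the C5 oxygen out of the acylation in step 5.

**Step 4**
Reactants: 6 (5R)-9-[(tert-butyldiphenylsilyl)oxy]-5-[(triethylsilyl)oxy]non-1-ene
Product: 8 (4R)-8-[(tert-butyldiphenylsilyl)oxy]-4-[(triethylsilyl)oxy]octanal, via ozonide 7 (not isolated)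
Conditions: O3, CH2Cl2, −78 °C; then PPh3, −78 °C to rt
Reagents that add atoms: ozone, [O-][O+]=O
Why: Ozonolysis (Criegee mechanism) with reductive PPh3 work-up cleaves the only C=C bond to the C8 aldehyde, and both silyl ethers are inert in methanol-free CH2Cl2.

**Step 5**
Reactants: 8 (4R)-8-[(tert-butyldiphenylsilyl)oxy]-4-[(triethylsilyl)oxy]octanal; 9 ethynylmagnesium bromide
Product: 11 (3RS,6R)-10-[(tert-butyldiphenylsilyl)oxy]-6-[(triethylsilyl)oxy]dec-1-yn-3-yl pentafluorobenzoate (both epimers at the ester carbon C8), via magnesium alkoxide 10 (not isolated)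
Conditions: 9 (1.3 equiv), THF, 0 °C; then C6F5COCl (1.6 equiv), 0 °C to rt
Reagents that add atoms: pentafluorobenzoyl chloride, O=C(Cl)c1c(F)c(F)c(F)c(F)c1F
Why: 1,2-Addition of an alkynyl Grignard reagent to an aldehyde is followed by in-flask O-acylation of the magnesium alkoxide, and the lack of control from the remote C5 centre is harmless because step 7 erases the C8 configuration.

**Step 6**
Reactants: 11 (3RS,6R)-10-[(tert-butyldiphenylsilyl)oxy]-6-[(triethylsilyl)oxy]dec-1-yn-3-yl pentafluorobenzoate
Product: 12 (3RS,6R)-10-[(tert-butyldiphenylsilyl)oxy]-6-hydroxydec-1-yn-3-yl pentafluorobenzoate (both epimers at C8)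
Conditions: AcOH/THF/H2O (3:1:1), rt
Reagents that add atoms: none
Why: Acid-catalysed silyl ether hydrolysis discriminates sharply between the labile secondary TES ether and the acid-stable TBDPS ether, and the weakly acidic medium disfavours ester migration to the freed C5 hydroxyl.

**Step 7**
Reactants: 12 (3RS,6R)-10-[(tert-butyldiphenylsilyl)oxy]-6-hydroxydec-1-yn-3-yl pentafluorobenzoate
Product: 14 tert-butyl{4-[(2R,5S)-5-ethynyloxolan-2-yl]butoxy}diphenylsilane, via copper allenylidene 13 (not isolated)
Conditions: Cu(CH3CN)4BF4 (10 mol %), (S,S)-Ph-pybox (12 mol %), iPr2NEt (2 equiv), CH2Cl2 (0.01 M), −20 °C to rt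
Reagents that add atoms: none
Why: Proposed new method: iPr2NEt and the copper–pybox cation convert the terminal alkyne of 12 into a copper acetylide, which expels pentafluorobenzoate to give allenylidene 13 with a trigonal C8, so that both C8 epimers merge into one species; the C5 oxygen then adds to C8 and protonation at C10 frees 14 and the catalyst. The closest known reaction types are the copper–pybox propargylic etherification of propargylic esters with external alcohols and the intramolecular copper–pybox propargylic amination, and for non-aromatic esters a pentafluorobenzoate is a known remedy for the sluggish ionisation of acetates. The oxolane closes in the 5-exo-trig mode, the C8=C9 bond of the cumulene staying outside the new ring. The new C8 centre (S) is controlled by the chiral pybox pocket, which leaves one face of C8 open, backed by the fixed 5R centre, whose side chain prefers to sit trans to the bulky copper-bearing arm in the envelope-like transition state. The step needs face selectivity at C8 and chemoselectivity for the internal oxygen over loss of a C7 proton and over outside nucleophiles, and the substrate secures the latter by the 1,4-placement of C5–OH and C8 and by offering no other free OH or NH (C1 silylated), helped by a tertiary amine, a non-nucleophilic solvent in place of methanol and high dilution. Any leakage to 8R gives the cis diastereomer, which chromatography should remove, so the enantiopurity rests on C5 alone.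

**Step 8**
Reactants: 14 tert-butyl{4-[(2R,5S)-5-ethynyloxolan-2-yl]butoxy}diphenylsilane
Product: 15 4-[(2R,5S)-5-ethynyloxolan-2-yl]butan-1-ol
Conditions: TBAF, THF, 0 °C to rt
Reagents that add atoms: none
Why: Fluoride-induced silyl ether cleavage is driven by the strong Si–F bond, and the ether ring and terminal alkyne are inert to TBAF.

**Step 9**
Reactants: 15 4-[(2R,5S)-5-ethynyloxolan-2-yl]butan-1-ol
Product: 16 4-[(2R,5S)-5-ethynyloxolan-2-yl]butanoic acid
Conditions: TEMPO (20 mol %), PhI(OAc)2 (2.5 equiv), MeCN/H2O (1:1), rt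
Reagents that add atoms: water, O
Why: Oxoammonium (TEMPO) oxidation with PhI(OAc)2 as terminal oxidant takes the primary alcohol through the aldehyde hydrate to the acid without touching the alkyne or the C8 centre.

**Step 10**
Reactants: 16 4-[(2R,5S)-5-ethynyloxolan-2-yl]butanoic acid
Product: 17 methyl 4-[(2R,5S)-5-ethynyloxolan-2-yl]butanoate
Conditions: MeI, K2CO3, DMF, rt
Reagents that add atoms: iodomethane, CI
Why: SN2 O-alkylation of the carboxylate, with K2CO3 too weak to deprotonate the alkyne or to epimerise C8.

**Step 11**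
Reactants: 18 hept-6-yn-1-ol
Product: 20 (E)-7-iodohept-6-en-1-ol, via alkenylzirconocene 19 (not isolated)
Conditions: Cp2ZrHCl (2.3 equiv), THF, 0 °C to rt, dark; then I2, 0 °C
Reagents that add atoms: iodine, II
Why: Hydrozirconation–iodinolysis, in which the first equivalent of Cp2ZrHCl is consumed by the hydroxyl, the second adds syn with zirconium at the terminal carbon, and iodine replaces zirconium with retention, which sets the E C11=C12 geometry.

**Step 12**
Reactants: 20 (E)-7-iodohept-6-en-1-ol
Product: 21 (E)-7-iodohept-6-enal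
Conditions: TEMPO (10 mol %), PhI(OAc)2 (1.1 equiv), CH2Cl2, rt
Reagents that add atoms: none
Why: TEMPO/PhI(OAc)2 oxidation in anhydrous CH2Cl2 stops at the aldehyde and leaves the alkenyl iodide alone.

**Step 13**
Reactants: 21 (E)-7-iodohept-6-enal; 22 (triphenylphosphoranylidene)acetaldehyde
Product: 23 (2E,8E)-9-iodonona-2,8-dienal
Conditions: 22 (1.1 equiv), toluene, 80 °C
Reagents that add atoms: none
Why: Wittig olefination with a formyl-stabilised ylide is inherently E-selective and sets the C17=C18 geometry, while only a small excess of 22 limits a second homologation.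

**Step 14**
Reactants: 17 methyl 4-[(2R,5S)-5-ethynyloxolan-2-yl]butanoate; 23 (2E,8E)-9-iodonona-2,8-dienal
Product: 24 methyl 4-{(2R,5S)-5-[(3E,9E)-11-oxoundeca-3,9-dien-1-yn-1-yl]oxolan-2-yl}butanoate
Conditions: Pd(PPh3)2Cl2 (5 mol %), CuI (10 mol %), Et3N (3 equiv), degassed THF, rt
Reagents that add atoms: none
Why: Sonogashira coupling of a terminal alkyne with an alkenyl iodide runs at room temperature with retention of the E geometry, and the tertiary amine base cannot condense with the enal.

**Step 15**
Reactants: 24 methyl 4-{(2R,5S)-5-[(3E,9E)-11-oxoundeca-3,9-dien-1-yn-1-yl]oxolan-2-yl}butanoate; 25 (bromomethyl)triphenylphosphonium bromide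
Product: 27 methyl 4-{(2R,5S)-5-[(3E,9E,11Z)-12-bromododeca-3,9,11-trien-1-yn-1-yl]oxolan-2-yl}butanoate, via bromomethylidene ylide 26 (not isolated)
Conditions: 25 (1.5 equiv), KOtBu (1.4 equiv), THF, −78 °C; then 24, −78 °C, dark
Reagents that add atoms: none
Why: Wittig olefination with the non-stabilised bromomethylidene ylide at low temperature is kinetically cis-selective, which should set the Z C19=C20 bromoalkene, while a slight deficit of base avoids dehydrobromination and leaves the ester untouched.

**Compound list**
1 | 3-bromopropan-1-ol | OCCCBr | starting material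
2 | (3-bromopropoxy)(tert-butyl)diphenylsilane | CC(C)(C)[Si](c1ccccc1)(c1ccccc1)OCCCBr | intermediate
3 | (S)-1,2-epoxyhex-5-ene, (2S)-2-(but-3-en-1-yl)oxirane | C=CCC[C@H]1CO1 | starting material
4 | {3-[(tert-butyldiphenylsilyl)oxy]propyl}magnesium bromide (not isolated) | CC(C)(C)[Si](c1ccccc1)(c1ccccc1)OCCC[Mg]Br | intermediate
5 | (5R)-9-[(tert-butyldiphenylsilyl)oxy]non-1-en-5-ol | CC(C)(C)[Si](c1ccccc1)(c1ccccc1)OCCCC[C@@H](O)CCC=C | intermediate
6 | (5R)-9-[(tert-butyldiphenylsilyl)oxy]-5-[(triethylsilyl)oxy]non-1-ene | CC(C)(C)[Si](c1ccccc1)(c1ccccc1)OCCCC[C@@H](O[Si](CC)(CC)CC)CCC=C | intermediate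
7 | 1,2,4-trioxolane (ozonide) of 6, ring carbon unassigned (not isolated) | CC(C)(C)[Si](c1ccccc1)(c1ccccc1)OCCCC[C@@H](O[Si](CC)(CC)CC)CCC1OCOO1 | intermediate
8 | (4R)-8-[(tert-butyldiphenylsilyl)oxy]-4-[(triethylsilyl)oxy]octanal | CC(C)(C)[Si](c1ccccc1)(c1ccccc1)OCCCC[C@@H](O[Si](CC)(CC)CC)CCC=O | intermediate
9 | ethynylmagnesium bromide | C#C[Mg]Br | starting material
10 | bromomagnesium (3RS,6R)-10-[(tert-butyldiphenylsilyl)oxy]-6-[(triethylsilyl)oxy]dec-1-yn-3-olate (not isolated) | CC(C)(C)[Si](c1ccccc1)(c1ccccc1)OCCCC[C@@H](O[Si](CC)(CC)CC)CCC(O[Mg]Br)C#C | intermediate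
11 | (3RS,6R)-10-[(tert-butyldiphenylsilyl)oxy]-6-[(triethylsilyl)oxy]dec-1-yn-3-yl pentafluorobenzoate | CC(C)(C)[Si](c1ccccc1)(c1ccccc1)OCCCC[C@@H](O[Si](CC)(CC)CC)CCC(OC(=O)c1c(F)c(F)c(F)c(F)c1F)C#C | intermediate
12 | (3RS,6R)-10-[(tert-butyldiphenylsilyl)oxy]-6-hydroxydec-1-yn-3-yl pentafluorobenzoate | CC(C)(C)[Si](c1ccccc1)(c1ccccc1)OCCCC[C@@H](O)CCC(OC(=O)c1c(F)c(F)c(F)c(F)c1F)C#C | intermediate
13 | copper allenylidene cation from 12, pybox ligand left out of the SMILES (not isolated) | CC(C)(C)[Si](c1ccccc1)(c1ccccc1)OCCCC[C@@H](O)CCC=C=C=[Cu+] | intermediate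
14 | tert-butyl{4-[(2R,5S)-5-ethynyloxolan-2-yl]butoxy}diphenylsilane | CC(C)(C)[Si](c1ccccc1)(c1ccccc1)OCCCC[C@@H]1CC[C@@H](C#C)O1 | intermediate
15 | 4-[(2R,5S)-5-ethynyloxolan-2-yl]butan-1-ol | OCCCC[C@@H]1CC[C@@H](C#C)O1 | intermediate
16 | 4-[(2R,5S)-5-ethynyloxolan-2-yl]butanoic acid | OC(=O)CCC[C@@H]1CC[C@@H](C#C)O1 | intermediate
17 | methyl 4-[(2R,5S)-5-ethynyloxolan-2-yl]butanoate | COC(=O)CCC[C@@H]1CC[C@@H](C#C)O1 | intermediate
18 | hept-6-yn-1-ol | OCCCCCC#C | starting material
19 | (E)-alkenylzirconocene chloride carrying the zirconocene chloride alkoxide, cyclopentadienyl rings drawn sigma-bonded (not isolated) | Cl[Zr](C1C=CC=C1)(C1C=CC=C1)OCCCCC/C=C/[Zr](Cl)(C1C=CC=C1)C1C=CC=C1 | intermediate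
20 | (E)-7-iodohept-6-en-1-ol | OCCCCC/C=C/I | intermediate
21 | (E)-7-iodohept-6-enal | O=CCCCC/C=C/I | intermediate
22 | (triphenylphosphoranylidene)acetaldehyde | O=CC=P(c1ccccc1)(c1ccccc1)c1ccccc1 | starting material
23 | (2E,8E)-9-iodonona-2,8-dienal | O=C/C=C/CCCC/C=C/I | intermediate
24 | methyl 4-{(2R,5S)-5-[(3E,9E)-11-oxoundeca-3,9-dien-1-yn-1-yl]oxolan-2-yl}butanoate | COC(=O)CCC[C@@H]1CC[C@@H](C#C/C=C/CCCC/C=C/C=O)O1 | intermediate
25 | (bromomethyl)triphenylphosphonium bromide | BrC[P+](c1ccccc1)(c1ccccc1)c1ccccc1.[Br-] | starting material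
26 | (bromomethylidene)triphenylphosphorane (not isolated) | BrC=P(c1ccccc1)(c1ccccc1)c1ccccc1 | intermediate
27 | methyl 4-{(2R,5S)-5-[(3E,9E,11Z)-12-bromododeca-3,9,11-trien-1-yn-1-yl]oxolan-2-yl}butanoate | COC(=O)CCC[C@@H]1CC[C@@H](C#C/C=C/CCCC/C=C/C=C\Br)O1 | target

**Total step count:** 15
**Longest linear sequence:** 12 steps (steps 1–10, 14 and 15). Steps 11–13 build the side-chain fragment in parallel.

**Steps most likely to fail**

**1. Step 7 (ring closure).**
- What may go wrong: slow ionisation at the alkyl-substituted C8, loss of a C7 proton from the allenylidene in competition with ring closure, or weak face discrimination at C8.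
- Fallback with known chemistry, setting out from 5 and coming back at 14. The bis-homoallylic alcohol 5 is itself a substrate for the Mukaiyama aerobic oxidative cyclisation. The conditions are Co(modp)2 (a divalent cobalt complex, modp = 1-morpholinocarbamoyl-4,4-dimethylpentane-1,3-dionate), O2, t-BuOOH, i-PrOH, 50 °C.
- This reaction is known for a strong 2,5-trans preference with 1-substituted pent-4-en-1-ols and should give {(2S,5R)-5-[4-(tert-butyldiphenylsilyloxy)butyl]oxolan-2-yl}methanol F1.
- Dess–Martin oxidation should give (2S,5R)-5-[4-(tert-butyldiphenylsilyloxy)butyl]oxolane-2-carbaldehyde F2.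
- Ohira–Bestmann homologation [dimethyl (1-diazo-2-oxopropyl)phosphonate, K2CO3, MeOH, 0 °C to rt] then adds C10 and delivers 14.
- C8 is then set by substrate control from C5, and O–C8 is formed on the alkene instead of at a propargylic cation equivalent.

**2. Step 15 (bromoalkene).**
- What may go wrong: erosion of the Z selectivity of the halo-ylide olefination, or base-induced loss of HBr from the product.
- Fallback setting out from 24 and coming back at 27. Ramirez (Corey–Fuchs type) dibromoolefination (CBr4, PPh3, CH2Cl2, 0 °C) should give methyl 4-{(2R,5S)-5-[(3E,9E)-12,12-dibromododeca-3,9,11-trien-1-yn-1-yl]oxolan-2-yl}butanoate F3.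
- Hydrogenolysis follows with Bu3SnH (1 equiv, slow addition) and Pd(PPh3)4 (cat.) in toluene at rt. Zerovalent palladium inserts preferentially into the less hindered C–Br bond trans to the diene chain, which should leave the Z bromide 27.
- The geometry then stems from a site-selective oxidative addition and not from a kinetic olefination.

**3. Step 14 (fragment union).**
- What may go wrong: attrition of the enal in the amine/copper medium during the coupling.
- Fallback setting out from 17 and 20 and coming back at 24, with the coupling moved ahead of all aldehyde chemistry. Sonogashira coupling of 17 with the iodo alcohol 20 should give methyl 4-{(2R,5S)-5-[(3E)-9-hydroxynon-3-en-1-yn-1-yl]oxolan-2-yl}butanoate F4.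
- TEMPO/PhI(OAc)2 in CH2Cl2 should give methyl 4-{(2R,5S)-5-[(3E)-9-oxonon-3-en-1-yn-1-yl]oxolan-2-yl}butanoate F5.
- Wittig olefination with 22 should give 24.
- The price is two more steps in the linear sequence.

**Further compounds**
F1 | step 7 | {(2S,5R)-5-[4-(tert-butyldiphenylsilyloxy)butyl]oxolan-2-yl}methanol | CC(C)(C)[Si](c1ccccc1)(c1ccccc1)OCCCC[C@@H]1CC[C@@H](CO)O1
F2 | step 7 | (2S,5R)-5-[4-(tert-butyldiphenylsilyloxy)butyl]oxolane-2-carbaldehyde | CC(C)(C)[Si](c1ccccc1)(c1ccccc1)OCCCC[C@@H]1CC[C@@H](C=O)O1
F3 | step 15 | methyl 4-{(2R,5S)-5-[(3E,9E)-12,12-dibromododeca-3,9,11-trien-1-yn-1-yl]oxolan-2-yl}butanoate | COC(=O)CCC[C@@H]1CC[C@@H](C#C/C=C/CCCC/C=C/C=C(Br)Br)O1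
F4 | step 14 | methyl 4-{(2R,5S)-5-[(3E)-9-hydroxynon-3-en-1-yn-1-yl]oxolan-2-yl}butanoate | COC(=O)CCC[C@@H]1CC[C@@H](C#C/C=C/CCCCCO)O1
F5 | step 14 | methyl 4-{(2R,5S)-5-[(3E)-9-oxonon-3-en-1-yn-1-yl]oxolan-2-yl}butanoate | COC(=O)CCC[C@@H]1CC[C@@H](C#C/C=C/CCCCC=O)O1
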